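**Retrosynthetic overview**
1. The ten-membered carbocycle is closed last at C6–C7 by an electrochemically driven Pd/In umpolung allylation of an α-keto aldehyde; this one step also creates the 6-OH/5-ketone, the exo-methylene and the C6 and C7 stereocentres.
2. The γ-lactone (first ring) comes from a Morita–Baylis–Hillman adduct of a tartrate-derived aldehyde and methyl acrylate; its ring carbinol ester is the allyl precursor, so both secondary hydroxyls are acylated with the same acid.
3. C8 and C9 are the carbinol carbons of D-tartrate; C10 is set by chelation-controlled MeMgBr addition to a ketone made from the tartaric bis-Weinreb amide and a Grignard reagent.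
4. C1–C6 with the C4 methyl stereocentre come from (S)-β-citronellene; its vinyl group is the latent keto aldehyde.
5. Ring order: γ-lactone (step 8), then the ten-membered ring (step 12).

Assumption: locants C1–C15 follow germacrane numbering (lactone carbonyl C12, lactone O on C8, ester on C9, ketone C5), and compounds 1, 5, 11 and 15 are taken as purchasable.

**Route**

Step 1
Reactants: 1 (S)-β-citronellene
Product: 3 (4S)-4-methylhex-5-en-1-ol, via (4S)-4-methylhex-5-enal 2 (not isolated)
Conditions: O3 (1.0 equiv), CH2Cl2/MeOH 4:1, −78 °C; then NaBH4, −78 °C → rt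
Reagents that add atoms: ozone, [O-][O+]=O
Why: Chemoselective ozonolysis with reductive work-up; the electron-rich trisubstituted alkene is cleaved much faster than the vinyl group and the bought stereocentre is untouched.

Step 2
Reactants: 3 (4S)-4-methylhex-5-en-1-ol
Product: 4 (3S)-6-bromo-3-methylhex-1-ene
Conditions: CBr4, PPh3, CH2Cl2, 0 °C
Reagents that add atoms: carbon tetrabromide, BrC(Br)(Br)Br
Why: Appel bromination of a primary alcohol, remote from the stereocentre.

Step 3
Reactants: 5 dimethyl 2,3-O-isopropylidene-D-tartrate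
Product: 6 tartaric bis-Weinreb amide
Conditions: MeNH(OMe)·HCl (5 equiv), iPrMgCl (10 equiv), THF, −20 °C
Reagents that add atoms: N,O-dimethylhydroxylamine hydrochloride, CNOC.Cl
Why: Weinreb amide formation by aminolysis of the esters with the magnesium amide; the trans-acetonide stereocentres are not enolised at −20 °C.

Step 4
Reactants: 4 (3S)-6-bromo-3-methylhex-1-ene; 6 tartaric bis-Weinreb amide
Product: 8 keto Weinreb amide, via Grignard reagent 7 (not isolated)
Conditions: Mg, I2 (cat.), THF, 35 °C; then 6 (0.8 equiv), THF, −15 °C; cold 1 M HCl quench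
Reagents that add atoms: none
Why: Grignard mono-addition to a C2-symmetric bis-Weinreb amide; the first N-methoxy chelate persists until quench, so with about one equivalent only one amide becomes a ketone.

Step 5
Reactants: 8 keto Weinreb amide
Product: 9 tertiary alcohol Weinreb amide
Conditions: MeMgBr (1.5 equiv), MgBr2·OEt2 (1 equiv), CH2Cl2/Et2O, −78 °C; cold 1 M HCl quench
Reagents that add atoms: methylmagnesium bromide, C[Mg]Br
Why: Cram-chelate Grignard addition; magnesium bridges the ketone oxygen and the adjacent dioxolane oxygen on C9, so methyl adds anti to ring carbon C8 and gives 10R, while the Weinreb amide is inert at −78 °C.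

Step 6
Reactants: 9 tertiary alcohol Weinreb amide
Product: 10 hydroxy aldehyde
Conditions: iBu2AlH (2.5 equiv), THF, −78 °C; aq. KNaC4H4O6
Reagents that add atoms: none
Why: Weinreb amide reduction stops at the aldehyde through the stable aluminium hemiaminal chelate; the trans-acetonide prevents lactol formation with the tertiary hydroxyl.

Step 7
Reactants: 10 hydroxy aldehyde; 11 methyl acrylate
Product: 12 Morita–Baylis–Hillman adduct
Conditions: DABCO (1 equiv), methyl acrylate (5 equiv), MeOH, rt, 3–5 d
Reagents that add atoms: none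
Why: Morita–Baylis–Hillman reaction of an α-alkoxy aldehyde; the new carbinol forms as an epimer mixture, which is harmless because this carbon later carries the leaving group and is re-set in step 12.

Step 8
Reactants: 12 Morita–Baylis–Hillman adduct
Product: 14 triol lactone, via tetraol methyl ester 13 (not isolated)
Conditions: 2 M HCl/THF 1:3, rt; concentrate; PPTS (cat.), toluene, 60 °C
Reagents that add atoms: none
Why: Acetonide hydrolysis followed by lactonisation of the C8 hydroxyl onto the acrylate ester; the five-membered γ-lactone is favoured over the six-membered alternative through the C9 hydroxyl, and C8/C9 are not touched.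

Step 9
Reactants: 14 triol lactone; 15 (2E)-3-methylpent-2-enoic acid (2.6 equiv)
Product: 16 bis-ester
Conditions: DIC, DMAP (0.2 equiv), CH2Cl2, 0 °C → rt
Reagents that add atoms: none
Why: Steglich esterification of both secondary hydroxyls (tertiary C10–OH inert); it installs the natural C9 ester and turns the ring carbinol into an activated allylic ester, so no differentiation is needed.

Step 10
Reactants: 16 bis-ester
Product: 17 terminal diol
Conditions: OsO4 (2 mol %), NMO (1.1 equiv), citric acid (1 equiv), tBuOH/H2O 1:1, 0 °C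
Reagents that add atoms: N-methylmorpholine N-oxide, C[N+]1([O-])CCOCC1; water, O
Why: Upjohn dihydroxylation; electrophilic OsO4 takes the unhindered vinyl group far faster than the three electron-poor acrylate-type alkenes, and citric acid keeps the liberated amine protonated so it cannot attack the allylic ester.

Step 11
Reactants: 17 terminal diol
Product: 18 α-keto aldehyde
Conditions: IBX (3 equiv), EtOAc, 75 °C
Reagents that add atoms: none
Why: IBX oxidation of a 1,2-diol to the 1,2-dicarbonyl without C–C cleavage under neutral conditions, which spares the tertiary alcohol, the allylic ester and the C4 stereocentre.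

Step 12
Reactants: 18 α-keto aldehyde
Product: 20 target CNP0197047.1, via allylindium dibromide 19 (not isolated)
Conditions: Pd(PPh3)4 (5 mol %), InBr3 (20 mol %), nBu4NBr (0.1 M), THF/H2O 4:1, undivided cell, Al anode, reticulated vitreous carbon cathode, 2 mA cm−2, 2.2 F mol−1, 18 added over 10 h (final 2 mM), 20 °C
Reagents that add atoms: none
Why: Proposed new method: an electroreductive Pd/In dual-catalytic umpolung allylation run as a macrocyclisation. Zerovalent palladium ionises the activated ring allylic ester to a π-allyl complex (erasing the epimeric ester carbon); monovalent indium, made from InBr3 at the cathode and regenerated there with the Al anode as electron source, transmetalates it reductively to allylindium 19. In water the keto aldehyde is shielded from cathodic reduction as its hydrate; 19 adds through ring carbon C7 to the aldehyde in a closed six-membered transition state, anti to the C8 side chain (7S, trans-lactone) and with the acyl residue equatorial (6S), forming the C6–C7 bond, the exo-methylene and the α-hydroxy ketone at once. The closest known chemistry is the stoichiometric Pd/InI umpolung allylation of aldehydes with allylic esters, the electrochemical regeneration of monovalent indium in intermolecular Barbier allylations, and the thermal chromium- or indium-mediated Barbier ring closures used for germacranolides.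

**Compound list**

1 | (S)-β-citronellene, (3S)-3,7-dimethylocta-1,6-diene | C=C[C@@H](C)CCC=C(C)C | starting material
2 | (4S)-4-methylhex-5-enal (not isolated) | C=C[C@@H](C)CCC=O | intermediate
3 | (4S)-4-methylhex-5-en-1-ol | C=C[C@@H](C)CCCO | intermediate
4 | (3S)-6-bromo-3-methylhex-1-ene | C=C[C@@H](C)CCCBr | intermediate
5 | dimethyl (4S,5S)-2,2-dimethyl-1,3-dioxolane-4,5-dicarboxylate (dimethyl 2,3-O-isopropylidene-D-tartrate) | COC(=O)[C@H]1OC(C)(C)O[C@@H]1C(=O)OC | starting material
6 | (4S,5S)-N4,N5-dimethoxy-N4,N5,2,2-tetramethyl-1,3-dioxolane-4,5-dicarboxamide | CON(C)C(=O)[C@H]1OC(C)(C)O[C@@H]1C(=O)N(C)OC | intermediate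
7 | [(4S)-4-methylhex-5-en-1-yl]magnesium bromide (not isolated) | C=C[C@@H](C)CCC[Mg]Br | intermediate
8 | (4S,5S)-N-methoxy-N,2,2-trimethyl-5-[(5S)-5-methylhept-6-enoyl]-1,3-dioxolane-4-carboxamide | C=C[C@@H](C)CCCC(=O)[C@H]1OC(C)(C)O[C@@H]1C(=O)N(C)OC | intermediate
9 | (4S,5S)-5-[(2R,6S)-2-hydroxy-6-methyloct-7-en-2-yl]-N-methoxy-N,2,2-trimethyl-1,3-dioxolane-4-carboxamide | C=C[C@@H](C)CCC[C@@](C)(O)[C@H]1OC(C)(C)O[C@@H]1C(=O)N(C)OC | intermediate
10 | (4S,5S)-5-[(2R,6S)-2-hydroxy-6-methyloct-7-en-2-yl]-2,2-dimethyl-1,3-dioxolane-4-carbaldehyde | C=C[C@@H](C)CCC[C@@](C)(O)[C@H]1OC(C)(C)O[C@@H]1C=O | intermediate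
11 | methyl acrylate | C=CC(=O)OC | starting material
12 | methyl 2-[hydroxy{(4R,5S)-5-[(2R,6S)-2-hydroxy-6-methyloct-7-en-2-yl]-2,2-dimethyl-1,3-dioxolan-4-yl}methyl]prop-2-enoate (carbinol epimers) | C=C[C@@H](C)CCC[C@@](C)(O)[C@H]1OC(C)(C)O[C@@H]1C(O)C(=C)C(=O)OC | intermediate
13 | methyl (4R,5S,6R,10S)-3,4,5,6-tetrahydroxy-6,10-dimethyl-2-methylidenedodec-11-enoate (C3 epimers; not isolated) | C=C[C@@H](C)CCC[C@@](C)(O)[C@@H](O)[C@H](O)C(O)C(=C)C(=O)OC | intermediate
14 | (5R)-5-[(1S,2R,6S)-1,2-dihydroxy-2,6-dimethyloct-7-en-1-yl]-4-hydroxy-3-methylideneoxolan-2-one (C4 epimers) | C=C[C@@H](C)CCC[C@@](C)(O)[C@@H](O)[C@@H]1OC(=O)C(=C)C1O | intermediate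
15 | (2E)-3-methylpent-2-enoic acid | CC/C(C)=C/C(=O)O | starting material
16 | (1S,2R,6S)-2-hydroxy-2,6-dimethyl-1-[(2R)-4-methylidene-3-{[(2E)-3-methylpent-2-enoyl]oxy}-5-oxooxolan-2-yl]oct-7-en-1-yl (2E)-3-methylpent-2-enoate (epimers at oxolane C3) | C=C[C@@H](C)CCC[C@@](C)(O)[C@@H](OC(=O)/C=C(\C)CC)[C@@H]1OC(=O)C(=C)C1OC(=O)/C=C(\C)CC | intermediate
17 | (1S,2R,6S)-2,7,8-trihydroxy-2,6-dimethyl-1-[(2R)-4-methylidene-3-{[(2E)-3-methylpent-2-enoyl]oxy}-5-oxooxolan-2-yl]octyl (2E)-3-methylpent-2-enoate (epimers at C7 and oxolane C3) | OCC(O)[C@@H](C)CCC[C@@](C)(O)[C@@H](OC(=O)/C=C(\C)CC)[C@@H]1OC(=O)C(=C)C1OC(=O)/C=C(\C)CC | intermediate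
18 | (1S,2R,6S)-2-hydroxy-2,6-dimethyl-7,8-dioxo-1-[(2R)-4-methylidene-3-{[(2E)-3-methylpent-2-enoyl]oxy}-5-oxooxolan-2-yl]octyl (2E)-3-methylpent-2-enoate (epimers at oxolane C3) | O=CC(=O)[C@@H](C)CCC[C@@](C)(O)[C@@H](OC(=O)/C=C(\C)CC)[C@@H]1OC(=O)C(=C)C1OC(=O)/C=C(\C)CC | intermediate
19 | (1S,2R,6S)-1-{(2R)-4-[(dibromoindiganyl)methyl]-5-oxo-2,5-dihydrofuran-2-yl}-2-hydroxy-2,6-dimethyl-7,8-dioxooctyl (2E)-3-methylpent-2-enoate (not isolated) | O=CC(=O)[C@@H](C)CCC[C@@](C)(O)[C@@H](OC(=O)/C=C(\C)CC)[C@@H]1OC(=O)C(C[In](Br)Br)=C1 | intermediate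
20 | CNP0197047.1, (4S,6S,7S,8R,9S,10R)-6,10-dihydroxy-9-[(2E)-3-methylpent-2-enoyloxy]-5-oxogermacr-11(13)-en-12,8-olide (trans-fused α-methylene-γ-lactone) | C=C1C(=O)O[C@@H]2[C@@H]1[C@H](O)C(=O)[C@@H](C)CCC[C@@](C)(O)[C@H]2OC(=O)/C=C(\C)CC | target

**Step count**

Total steps: 12. Longest linear sequence: 11 (steps 1, 2, 4–12 from 1); 10 from 5 (steps 3–12).

**Steps most likely to fail and fallbacks**

Step 12 (the new electrochemical ring closure). Risks:
- cathodic reduction of the 1,2-dicarbonyl if it is not fully hydrated;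
- O-allylation of the π-allyl complex by the C10 hydroxyl;
- oligomerisation;
- the wrong C6 epimer if the keto group chelates indium.

Fallback with known chemistry, setting out from 18: MgBr2·OEt2 (THF, 0 °C) exchanges the activated ring allylic ester for bromide with allylic transposition, giving the 3-(bromomethyl)butenolide keto aldehyde F1. F1 is then cyclised by the established stoichiometric Barbier protocol (In powder, THF/H2O 1:1, 2 mM, 25 °C), in which the allylindium adds through the ring γ-carbon exactly as bromomethyl-butenolides do intermolecularly. This returns to the route at 20.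

Step 5 (C10 configuration). If the dioxolane oxygen chelates poorly and Felkin-type addition dominates, the wrong tertiary carbinol results. Fallback, setting out from 6: the two carbon substituents are introduced in the reverse order. MeMgBr (1.1 equiv, THF, −15 °C) gives the methyl ketone mono-Weinreb amide F2. Grignard reagent 7 is then added under non-chelating conditions (CeCl3, THF, −78 °C); the same Felkin preference now delivers the 10R carbinol, returning to the route at 9.

Step 10 (chemoselective dihydroxylation). The α-methylene lactone may be osmylated competitively, or the allylic ester lost. Fallback, setting out from 16: the vinyl group is addressed by electrophilic epoxidation instead of osmylation. mCPBA (NaHCO3, CH2Cl2, 0 °C → rt) does not touch acrylate-type alkenes and gives the terminal epoxide F3. Acid-catalysed hydrolytic opening (HClO4 cat., THF/H2O, rt) then returns to the route at 17.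

Further compounds
F1 | step 12 | (1S,2R,6S)-1-[(2R)-4-(bromomethyl)-5-oxo-2,5-dihydrofuran-2-yl]-2-hydroxy-2,6-dimethyl-7,8-dioxooctyl (2E)-3-methylpent-2-enoate | O=CC(=O)[C@@H](C)CCC[C@@](C)(O)[C@@H](OC(=O)/C=C(\C)CC)[C@@H]1OC(=O)C(CBr)=C1
F2 | step 5 | (4S,5S)-5-acetyl-N-methoxy-N,2,2-trimethyl-1,3-dioxolane-4-carboxamide | CC(=O)[C@H]1OC(C)(C)O[C@@H]1C(=O)N(C)OC
F3 | step 10 | (1S,2R,6S)-2-hydroxy-2-methyl-6-(oxiran-2-yl)-1-[(2R)-4-methylidene-3-{[(2E)-3-methylpent-2-enoyl]oxy}-5-oxooxolan-2-yl]heptyl (2E)-3-methylpent-2-enoate (epimers at the oxirane carbon and oxolane C3) | C1OC1[C@@H](C)CCC[C@@](C)(O)[C@@H](OC(=O)/C=C(\C)CC)[C@@H]2OC(=O)C(=C)C2OC(=O)/C=C(\C)CC
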